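Readings and results are simulated with made-up constants; scatter was added.

I counted amounts first, with the impurity written as a fraction of the starting material charge. By the end of Monday's and Tuesday's runs the starting material read 0.4% or less, so I counted what was not target as quenched substrate: 50.8% on Monday and 18.3% on Tuesday. Each unit quenched uses one unit of impurity, so I took the impurity present on average as its charge minus the quenched share divided by two.

| flask | starting material | protic impurity | remark | time |
|---|---|---|---|---|
| Tuesday's | 0.25 M (fed, over 0.80 min) | 0.062 M | run made earlier; the fed solution adds 0.25 times the starting volume |  |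
| Monday's | 0.25 M (fed, over 0.80 min) | 0.25 M | run made earlier; the fed solution adds 0.25 times the starting volume |  |
| Sunday's | 0.50 M (fed, over 0.80 min) | 0.125 M | run made earlier; the fed solution adds 0.25 times the starting volume |  |
| summer | 0.25 M (fed, over 0.80 min) | 0.125 M | the fed solution adds 0.25 times the starting volume | 6.0 min |
| autumn | 0.25 M (fed, over 1.5 min) | 0.125 M | the fed solution adds 0.25 times the starting volume | 6.0 min |
| noon | 0.25 M (fed, over 3.0 min) | 0.125 M | the fed solution adds 0.25 times the starting volume | 6.0 min |
| dusk | 0.25 M (fed, over 6.0 min) | 0.125 M | the fed solution adds 0.25 times the starting volume | 6.0 min |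

| run | time / min | target / % | starting material / % |
|---|---|---|---|
| Tuesday's | 1.00 | 54.0 | 30.4 |
| Tuesday's | 2.00 | 80.2 | 1.9 |
| Tuesday's | 3.00 | 81.4 | 0 |
| Tuesday's | 4.00 | 81.4 | 0 |
| Tuesday's | 5.00 | 82.3 | 0.4 |
| Tuesday's | 6.00 | 81.7 | 0.4 |
| Monday's | 0.417 | 13.3 | 20.8 |
| Monday's | 1.33 | 47.5 | 3.6 |
| Monday's | 2.00 | 49.2 | 0.3 |
| Monday's | 3.00 | 49.1 | 0.1 |
| Monday's | 5.00 | 49.5 | 0 |
| Monday's | 6.00 | 49.2 | 0 |
| Sunday's | 1.33 | 52.6 | 24.1 |
| Sunday's | 2.50 | 74.5 | 1.3 |
| Sunday's | 4.00 | 76.0 | 0 |
| Sunday's | 5.00 | 75.5 | 0.7 |
| Sunday's | 6.00 | 75.7 | 0 |

(standard deviation of a reading: 0.3 percentage points)

- charges are per starting volume, the dose included; the dosed solution carries all of it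
- what was read earlier has a scatter of 0.3 percentage points, one standard deviation
- steps thought possible: starting material -> target; starting material + protic impurity -> quenched substrate
- percentages count the whole charge, also what has not yet gone in
- "hardly changes" means that all values lie within two and a half points (for a concentration: within two and a half percent of the largest)

- amount of target at the end, in percent of the starting material charged for summer, autumn, noon, dusk, in this order
- how the row runs (falls, then rises / rises, then falls / falls all the way / hardly changes / rises all the way)

I divided quenched substrate by target, then divided that by the average impurity. Monday gave 1.38 and Tuesday 1.43. I called their mean the quench odds w, the quenched substrate formed per unit of target for each unit of average impurity, which came to 1.41, a selectivity factor at this charge and dose.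

Summer has the same charge and dose as those runs, with impurity at 0.500 of the charge. In one extreme version of summer none of the impurity is used, and target is 58.7%. In the other, the impurity has been lowered by that version's large quench, and target is 70.8%. By this rule the real flask must lie between them, because the first overstates the impurity and the second understates it. Going round once more gave 66.8%. This w was read at a dose of 0.80 min, which is summer's dose, so I committed to the first point of the row and no further.

The forecast gave 67%, 68.5%, 71% and 69%, with the shape "rises, then falls". It said “yield rises from about 67 to 71%” before the last point drops.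

The flask gave 67.6%, 69.3%, 71.0% and 68.4%, with the shape "rises, then falls".

    starting material → target, rate k1*[starting material]/(1 + ([starting material]/sat1)) (0.0872 M, k = 0.0544 s⁻¹)
    starting material + protic impurity → quenched substrate (k = 0.255 M⁻¹ s⁻¹)

Dusk, which the forecast put at 69%, gave 68.4% with 4.51% of its starting material still unreacted at 6.00 min. My third round for summer stood 0.80 percentage points below the flask's 67.6%. Read backwards on noon, where target ended at 71.0%, the same rule gives w = 1.15, lower than the 1.41 from Monday's and Tuesday's runs.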